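**Plan**
- Retrosynthesis: after removal of the three masking groups (dioxolane, acetonide, O-methyl), the benzene ring is cut at C1–C6 (aldol), then at C5–C6 (Claisen acylation) and C3–C4 (γ-acylation of a dioxinone); the side chain is cut between its CH2 and its ketone carbon (Meldrum's acid acylation).
- Enabling feature: with the ring numbered C1 (CO2H), C2 (OH), C4 (OMe), C6 (2-oxotridecyl), oxygen sits on every second ring carbon and the carboxyl on C1. This is the imprint of a linear poly-β-carbonyl chain folded once, so C1–C6 can be closed by an intramolecular aldol of a diketo-dioxinone.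
- Forward: a keto-dioxinone (from trimethyldioxinone and acetyl chloride) and a ketal-protected β-keto Weinreb amide (from dodecanoyl chloride and Meldrum's acid) are joined to the open chain. The only carbocycle, the benzene ring, then arises in the cycloaromatization, with the dioxinone ring carried through as the acetonide of the salicylate.
- Endgame: methylation of the single free phenol, hydroxide opening of the benzodioxinone, acid release of the ketone.
- Stereochemistry: the target is achiral; the one transient stereocentre (carbinol of the aldol adduct) is racemic and is erased on dehydration.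

Key step: step 6

Remark: the target is taken as the open keto acid as drawn (not its lactol or isocoumarin form) and has no stereocentre; LiN(SiMe3)2 and LiN(iPr)2 are used as commercial solutions.

Step 1
Reactants: 1 2,2,6-trimethyl-4H-1,3-dioxin-4-one; 2 acetyl chloride
Product: 3 2,2-dimethyl-6-(2-oxopropyl)-4H-1,3-dioxin-4-one
Conditions: LiN(SiMe3)2 (1.05 equiv), THF, −78 °C; then AcCl (0.5 equiv), −78 °C; 1 M HCl quench
Reagents that add atoms: none
Why: The lithium dienolate of the dioxinone is acylated at its γ-carbon (the 6-methyl group) by the acid chloride, a vinylogous Claisen-type C-acylation in which the excess dienolate absorbs the proton of the more acidic product.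

Step 2
Reactants: 4 dodecanoyl chloride; 5 Meldrum's acid
Product: 7 methyl 3-oxotetradecanoate, via acyl Meldrum's acid 6 (not isolated)
Conditions: pyridine (2 equiv), CH2Cl2, 0 °C to rt; dilute HCl wash, concentrate; then MeOH, reflux
Reagents that add atoms: methanol, CO
Why: C-acylation of Meldrum's acid followed by methanolysis with loss of acetone and CO2 (Oikawa–Yonemitsu β-keto ester synthesis) should give the β-keto ester cleanly.

Step 3
Reactants: 7 methyl 3-oxotetradecanoate
Product: 8 methyl 2-(2-undecyl-1,3-dioxolan-2-yl)acetate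
Conditions: ethylene glycol (3 equiv), p-TsOH·H2O (cat.), toluene, reflux, Dean–Stark
Reagents that add atoms: ethylene glycol, OCCO
Why: Acid-catalysed ketalization with azeotropic removal of water masks the ketone of the β-keto ester as the dioxolane, a standard protection.

Step 4
Reactants: 8 methyl 2-(2-undecyl-1,3-dioxolan-2-yl)acetate
Product: 9 N-methoxy-N-methyl-2-(2-undecyl-1,3-dioxolan-2-yl)acetamide
Conditions: MeNHOMe·HCl (1.5 equiv), iPrMgCl (3 equiv), THF, −20 to 0 °C; aq. NH4Cl
Reagents that add atoms: N,O-dimethylhydroxylamine hydrochloride, CNOC.Cl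
Why: The chloromagnesium amide formed in the flask converts the ester directly into the Weinreb amide (aminolysis of an ester by a magnesium amide), and the base-stable dioxolane is untouched.

Step 5
Reactants: 3 2,2-dimethyl-6-(2-oxopropyl)-4H-1,3-dioxin-4-one; 9 N-methoxy-N-methyl-2-(2-undecyl-1,3-dioxolan-2-yl)acetamide
Product: 10 2,2-dimethyl-6-[2,4-dioxo-5-(2-undecyl-1,3-dioxolan-2-yl)pentyl]-4H-1,3-dioxin-4-one
Conditions: 3 (2.2 equiv), LiN(iPr)2 (4.5 equiv), THF, −78 to −40 °C; then 9, −78 to −20 °C; sat. aq. NH4Cl
Reagents that add atoms: none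
Why: The dianion of the keto-dioxinone reacts at its terminal carbanion (Weiler-type dianion) with the Weinreb amide in a Claisen-type acylation, the chelated tetrahedral intermediate releasing the 1,3-diketone only on work-up.

Step 6
Reactants: 10 2,2-dimethyl-6-[2,4-dioxo-5-(2-undecyl-1,3-dioxolan-2-yl)pentyl]-4H-1,3-dioxin-4-one
Product: 12 7-hydroxy-2,2-dimethyl-5-[(2-undecyl-1,3-dioxolan-2-yl)methyl]-4H-benzo[d][1,3]dioxin-4-one, via cyclic aldol carbinol 11 (not isolated)
Conditions: Et3N (excess), CH2Cl2, rt
Reagents that add atoms: none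
Why: With the side chain numbered C1' to C5' from the dioxinone, Et3N removes a proton from the doubly activated C1' methylene to give the extended enolate, whose dioxinone α-carbon C5 adds to the C4' ketone in an intramolecular aldol to give carbinol 11; E1cB loss of water and enolization of the C2' ketone then give the phenol, the ring being closed through the bond that becomes C1–C6 of the target. The closest known reaction type is the amine- or carbonate-mediated biomimetic cycloaromatization of 6-(2,4-dioxoalkyl)-1,3-dioxin-4-ones to isopropylidene-protected β-resorcylates. The one new ring closes in a 6-(enolexo)-exo-trig mode, the O–C4=C5 enolate bond lying outside the forming ring and the oxygen of the attacked carbonyl being exocyclic. No stereocentre remains, since the carbinol carbon of 11 forms as a racemate and becomes sp2 on dehydration. The step needs fold selectivity: the dioxolane removes the outermost carbonyl as an electrophile, so the C1' carbanion cannot close the alternative six-membered ring that would lead to an acylresorcinol, and the mild base together with the low electrophilicity of the dioxinone carbonyl should suppress the Claisen-type closure from C3'. The surviving acetonide ties the C2 oxygen to the carboxyl, so the only free phenol is the one destined to become the methoxyl.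

Step 7
Reactants: 12 7-hydroxy-2,2-dimethyl-5-[(2-undecyl-1,3-dioxolan-2-yl)methyl]-4H-benzo[d][1,3]dioxin-4-one
Product: 13 7-methoxy-2,2-dimethyl-5-[(2-undecyl-1,3-dioxolan-2-yl)methyl]-4H-benzo[d][1,3]dioxin-4-one
Conditions: MeI (1.5 equiv), K2CO3 (2 equiv), acetone, rt
Reagents that add atoms: iodomethane, CI
Why: Williamson ether synthesis on the only free phenol, with the other oxygen and the carboxyl locked in the acetonide and the ketal inert to carbonate.

Step 8
Reactants: 13 7-methoxy-2,2-dimethyl-5-[(2-undecyl-1,3-dioxolan-2-yl)methyl]-4H-benzo[d][1,3]dioxin-4-one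
Product: 14 2-hydroxy-4-methoxy-6-[(2-undecyl-1,3-dioxolan-2-yl)methyl]benzoic acid
Conditions: KOH (2 M aq., excess), 1,4-dioxane, 60 °C; then 1 M HCl, 0 °C, to pH 3, immediate extraction
Reagents that add atoms: potassium hydroxide, [K+].[OH-]
Why: Hydroxide adds to the acylal-type lactone carbonyl of the benzodioxinone and the hemiketal that is released collapses to acetone and the phenoxide (saponification), while the dioxolane is stable to base and keeps the ketone out of enolate chemistry.

Step 9
Reactants: 14 2-hydroxy-4-methoxy-6-[(2-undecyl-1,3-dioxolan-2-yl)methyl]benzoic acid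
Product: 15 2-hydroxy-4-methoxy-6-(2-oxotridecyl)benzoic acid
Conditions: 1 M aq. HCl–THF (1:2), rt
Reagents that add atoms: water, O
Why: Acid-catalysed hydrolysis of the dialkyl ketone dioxolane should proceed at room temperature in a water-rich medium, conditions mild enough to avoid dehydrative lactonization or decarboxylation of the salicylic acid.

**Compound list**
1 | 2,2,6-trimethyl-4H-1,3-dioxin-4-one | CC1=CC(=O)OC(C)(C)O1 | starting material
2 | acetyl chloride | CC(Cl)=O | starting material
3 | 2,2-dimethyl-6-(2-oxopropyl)-4H-1,3-dioxin-4-one | CC(=O)CC1=CC(=O)OC(C)(C)O1 | intermediate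
4 | dodecanoyl chloride | CCCCCCCCCCCC(Cl)=O | starting material
5 | Meldrum's acid (2,2-dimethyl-1,3-dioxane-4,6-dione) | CC1(C)OC(=O)CC(=O)O1 | starting material
6 | 5-(1-hydroxydodecylidene)-2,2-dimethyl-1,3-dioxane-4,6-dione (acyl Meldrum's acid, not isolated) | CCCCCCCCCCCC(O)=C1C(=O)OC(C)(C)OC1=O | intermediate
7 | methyl 3-oxotetradecanoate | CCCCCCCCCCCC(=O)CC(=O)OC | intermediate
8 | methyl 2-(2-undecyl-1,3-dioxolan-2-yl)acetate | CCCCCCCCCCCC1(CC(=O)OC)OCCO1 | intermediate
9 | N-methoxy-N-methyl-2-(2-undecyl-1,3-dioxolan-2-yl)acetamide | CCCCCCCCCCCC1(CC(=O)N(C)OC)OCCO1 | intermediate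
10 | 2,2-dimethyl-6-[2,4-dioxo-5-(2-undecyl-1,3-dioxolan-2-yl)pentyl]-4H-1,3-dioxin-4-one | CCCCCCCCCCCC1(OCCO1)CC(=O)CC(=O)CC1=CC(=O)OC(C)(C)O1 | intermediate
11 | racemic 5-hydroxy-2,2-dimethyl-5-[(2-undecyl-1,3-dioxolan-2-yl)methyl]-5,6-dihydro-4H-benzo[d][1,3]dioxine-4,7(8H)-dione (cyclic aldol carbinol, not isolated) | CCCCCCCCCCCC1(OCCO1)CC2(O)CC(=O)CC3=C2C(=O)OC(C)(C)O3 | intermediate
12 | 7-hydroxy-2,2-dimethyl-5-[(2-undecyl-1,3-dioxolan-2-yl)methyl]-4H-benzo[d][1,3]dioxin-4-one | CCCCCCCCCCCC1(OCCO1)Cc1cc(O)cc2OC(C)(C)OC(=O)c12 | intermediate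
13 | 7-methoxy-2,2-dimethyl-5-[(2-undecyl-1,3-dioxolan-2-yl)methyl]-4H-benzo[d][1,3]dioxin-4-one | CCCCCCCCCCCC1(OCCO1)Cc1cc(OC)cc2OC(C)(C)OC(=O)c12 | intermediate
14 | 2-hydroxy-4-methoxy-6-[(2-undecyl-1,3-dioxolan-2-yl)methyl]benzoic acid | CCCCCCCCCCCC1(OCCO1)Cc1cc(OC)cc(O)c1C(=O)O | intermediate
15 | 2-hydroxy-4-methoxy-6-(2-oxotridecyl)benzoic acid | CCCCCCCCCCCC(=O)Cc1cc(OC)cc(O)c1C(=O)O | target

**Step count**
Total: 9 steps. Longest linear sequence: 8 steps (steps 2 to 9, from dodecanoyl chloride); step 1 is the one-step side branch.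

**Steps most likely to fail**

Step 5. The dianion may act as a base toward the α-methylene of the Weinreb amide (proton transfer in place of C–C bond formation), and the resulting amide enolate may open the dioxolane by β-elimination. The fallback replaces the Claisen acylation by an aldol addition and an oxidation. It sets out from 9 and 3. Reduction of 9 with iBu2AlH (THF, −78 °C) should give 2-(2-undecyl-1,3-dioxolan-2-yl)acetaldehyde F1. Addition of the dianion of 3 (LiN(iPr)2, THF, −78 °C) to this far more electrophilic carbonyl should give racemic 6-[4-hydroxy-2-oxo-5-(2-undecyl-1,3-dioxolan-2-yl)pentyl]-2,2-dimethyl-4H-1,3-dioxin-4-one F2. Oxidation of the secondary alcohol with Dess–Martin periodinane (NaHCO3, CH2Cl2, 0 °C to rt) returns to the route at 10.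

Step 6. The cyclization may stall before dehydration, or the enolized diketone may close through oxygen (pyranone formation) in place of the carbon–carbon aldol. The fallback keeps the same C1–C6 aldol but runs it on the open-chain ester. It sets out from 10. Heating in toluene at 110 °C with benzyl alcohol expels acetone and traps the acylketene as benzyl 3,5,7-trioxo-8-(2-undecyl-1,3-dioxolan-2-yl)octanoate F3. Cs2CO3 in THF followed by AcOH should aromatize it to benzyl 2,4-dihydroxy-6-[(2-undecyl-1,3-dioxolan-2-yl)methyl]benzoate F4. The 4-hydroxyl, which is not hydrogen-bonded to the ester, is methylated selectively (MeI, 1.05 equiv, K2CO3, acetone) to benzyl 2-hydroxy-4-methoxy-6-[(2-undecyl-1,3-dioxolan-2-yl)methyl]benzoate F5. Hydrogenolysis (H2, Pd/C, EtOAc) returns to the route at 14.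

Step 9. Once the ketone is set free next to the carboxylic acid, acid may promote enol-lactonization toward an isocoumarin or protodecarboxylation of the electron-rich salicylic acid. The fallback inverts the order of the two unmasking events, so that the free acid meets acid only in a cold work-up. It sets out from 13. Hydrolysis of the ketal on this neutral benzodioxinone (1 M aq. HCl–THF, rt) should give 7-methoxy-2,2-dimethyl-5-(2-oxotridecyl)-4H-benzo[d][1,3]dioxin-4-one F6. Opening with degassed 2 M aq. KOH in 1,4-dioxane at 50 °C, then acidification at 0 °C to pH 3 and immediate extraction, arrives at 15.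

**Further compounds**
F1 | step 5 | 2-(2-undecyl-1,3-dioxolan-2-yl)acetaldehyde | CCCCCCCCCCCC1(CC=O)OCCO1
F2 | step 5 | racemic 6-[4-hydroxy-2-oxo-5-(2-undecyl-1,3-dioxolan-2-yl)pentyl]-2,2-dimethyl-4H-1,3-dioxin-4-one | CCCCCCCCCCCC1(OCCO1)CC(O)CC(=O)CC1=CC(=O)OC(C)(C)O1
F3 | step 6 | benzyl 3,5,7-trioxo-8-(2-undecyl-1,3-dioxolan-2-yl)octanoate | CCCCCCCCCCCC1(OCCO1)CC(=O)CC(=O)CC(=O)CC(=O)OCc1ccccc1
F4 | step 6 | benzyl 2,4-dihydroxy-6-[(2-undecyl-1,3-dioxolan-2-yl)methyl]benzoate | CCCCCCCCCCCC1(OCCO1)Cc1cc(O)cc(O)c1C(=O)OCc1ccccc1
F5 | step 6 | benzyl 2-hydroxy-4-methoxy-6-[(2-undecyl-1,3-dioxolan-2-yl)methyl]benzoate | CCCCCCCCCCCC1(OCCO1)Cc1cc(OC)cc(O)c1C(=O)OCc1ccccc1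
F6 | step 9 | 7-methoxy-2,2-dimethyl-5-(2-oxotridecyl)-4H-benzo[d][1,3]dioxin-4-one | CCCCCCCCCCCC(=O)Cc1cc(OC)cc2OC(C)(C)OC(=O)c12
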